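**Retrosynthetic overview**

1. Numbering: C1 ketone, C2=C3(Me) enone alkene, C4 and C11 the cyclobutane CH carbons on C3 and C1, C5 the cyclobutane CH next to C6 (CMe2), C7 the isovalerate carbinol, C8 the CH2, C9 the tiglate carbinol, C10 the quaternary C–Me. The strategy rests on one feature: C4, the γ-carbon of the C1 enone, lies 1,4 to C10 (through C5–C11), and C10's neighbour C9 bears oxygen. A C9,C10-epoxide and a C1 silyl dienol ether in a cis-fused cyclohexadiene/cycloheptane bicycle can therefore form C4–C10, which closes the cyclobutane and with it the bicyclo[3.1.1]heptenone and the bicyclo[4.1.1]octane.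
2. Target ⇒ C9 alcohol 24 (tiglate last) ⇒ dienol ether epoxide 23 (C4–C10) ⇒ epoxy enone 22 ⇒ dienone 21, whose C9=C10(Me) unit comes from the enol triflate of a C10 ketone and MeZnCl.
3. The seven-membered carbocycle (C5–C11) comes from a cis-fused bicyclic δ-lactone by SmI2 ring expansion (C9–C10 formed, O7–C10 cleaved). The six-membered carbocycle comes from a Diels–Alder reaction of a 1-silyloxy-3-methyldiene with an α,β-unsaturated δ-lactone, anti to the C7 side chain.
4. The lactone comes from acrylate ring-closing metathesis after an iridium-catalysed tert-prenylation that sets C7.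
5. Ring order: δ-lactone (temporary) → cyclohexene → cycloheptanone → cyclobutane.

Key step: step 17

Remarks on the chemistry:
- "Upper face" means the face of the seven-membered ring that carries H5 and H11. C1, C4 and the C7 oxygen lie on the lower face; the epoxide oxygen lies on the upper face.
- The (R)-SEGPHOS iridium catalyst is assumed, by analogy with related reverse prenylations, to give the R carbinol 5; if the sense is the opposite, the (S)-ligand is used.
- The C1 configuration drawn for 11–20 is that of the endo adduct; it is of no consequence and is erased in step 14.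

Step 1
Reactants: 1 propane-1,3-diol
Product: 2 3-[(4-methoxybenzyl)oxy]propan-1-ol
Conditions: NaH (1 equiv), PMBCl (1 equiv), Bu4NI (cat.), THF–DMF, 0 °C to rt; diol 3 equiv
Reagents that add atoms: 4-methoxybenzyl chloride, COc1ccc(CCl)cc1
Why: Williamson ether synthesis, in which the excess of diol makes the mono-ether the main product.

Step 2
Reactants: 2 3-[(4-methoxybenzyl)oxy]propan-1-ol; 3 3-methylbuta-1,2-diene
Product: 5 (R)-1-[(4-methoxybenzyl)oxy]-4,4-dimethylhex-5-en-3-ol, via 3-(4-methoxybenzyloxy)propanal 4 (not isolated)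
Conditions: [Ir(cod)Cl]2 (2.5 mol%), (R)-SEGPHOS (5 mol%), 4-cyano-3-nitrobenzoic acid (10 mol%), Cs2CO3 (20 mol%), 3 (3 equiv), toluene, 60 °C
Reagents that add atoms: none
Why: Krische iridium-catalysed transfer-hydrogenative reverse prenylation, in which the catalyst dehydrogenates 2 to aldehyde 4, hydrometalates the allene to a 1,1-dimethylallyl iridium species and adds it through its tertiary carbon in a closed chair transition state, so that the chiral C,O-benzoate catalyst sets C7 (R) while the quaternary C6 and the C5 vinyl group arise in the same bond formation.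

Step 3
Reactants: 5 (R)-1-[(4-methoxybenzyl)oxy]-4,4-dimethylhex-5-en-3-ol; 6 acryloyl chloride
Product: 7 (R)-1-[(4-methoxybenzyl)oxy]-4,4-dimethylhex-5-en-3-yl acrylate
Conditions: Et3N, DMAP (cat.), CH2Cl2, −20 to 0 °C
Reagents that add atoms: none
Why: DMAP-catalysed acylation of the secondary alcohol with the acid chloride gives the metathesis substrate without touching C7.

Step 4
Reactants: 7 (R)-1-[(4-methoxybenzyl)oxy]-4,4-dimethylhex-5-en-3-yl acrylate
Product: 8 (R)-6-{2-[(4-methoxybenzyl)oxy]ethyl}-5,5-dimethyl-5,6-dihydro-2H-pyran-2-one (O7–C10(=O)–C11=C5–C6–C7 ring)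
Conditions: second-generation Hoveyda–Grubbs catalyst (5 mol%), toluene, 80 °C, argon sparge
Reagents that add atoms: none
Why: Ring-closing metathesis of the acrylate onto the neopentyl-type vinyl group is driven by loss of ethene and helped by the gem-dimethyl group, and closes the six-membered α,β-unsaturated lactone without touching a stereocentre.

Step 5
Reactants: 9 3-methylbut-2-enal
Product: 10 (E)-tert-butyl(dimethyl)[(3-methylbuta-1,3-dien-1-yl)oxy]silane
Conditions: TBSOTf, Et3N, Et2O, 0 °C to rt
Reagents that add atoms: tert-butyldimethylsilyl trifluoromethanesulfonate, CC(C)(C)[Si](C)(C)OS(=O)(=O)C(F)(F)F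
Why: Soft enolisation of the enal through its O-silyl oxocarbenium ion removes a γ-proton (no α′ hydrogen exists) and gives the E 1-silyloxy diene.

Step 6
Reactants: 8 (R)-6-{2-[(4-methoxybenzyl)oxy]ethyl}-5,5-dimethyl-5,6-dihydro-2H-pyran-2-one; 10 (E)-tert-butyl(dimethyl)[(3-methylbuta-1,3-dien-1-yl)oxy]silane
Product: 11 cis-fused bicyclic δ-lactone (lactone O7–C10(=O); H5 and H11 cis; C4 on the lactone face opposite the C7 side chain; C1–OTBS; C2=C3(Me); C6 Me2; C7–CH2CH2OPMB)
Conditions: HNTf2 (10 mol%), 10 (1.5 equiv), CH2Cl2, −78 to −30 °C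
Reagents that add atoms: none
Why: Diels–Alder reaction of a 1-silyloxy-3-methyldiene with an α,β-unsaturated lactone under silyl triflimide catalysis (TBSNTf2 formed from HNTf2 and 10), in which the CH2 terminus C4 bonds to the β-carbon C5 and the oxygen-bearing C1 to the α-carbon C11 (ortho/para rule), suprafacial addition to the ring Z-alkene fixes the cis C5/C11 fusion, and the diene adds anti to the pseudo-equatorial C7 side chain and the pseudo-axial C6 methyl (the usual trans-4,6 mode of 6-substituted dihydropyranones), which places C4 cis to O7 once C7–C8 becomes a ring bond.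

Step 7
Reactants: 11 cis-fused bicyclic δ-lactone with CH2CH2OPMB side chain
Product: 12 primary alcohol (11 with C9–OH in place of C9–OPMB)
Conditions: DDQ (1.3 equiv), CH2Cl2–pH 7 buffer, 0 °C
Reagents that add atoms: none
Why: Oxidative cleavage of the electron-rich PMB ether by DDQ (hydride abstraction, then hydrolysis of the hemiacetal) leaves the allylic silyl ether, the alkene and the lactone untouched.

Step 8
Reactants: 12 primary alcohol
Product: 13 primary iodide (C9–I)
Conditions: I2, PPh3, imidazole, CH2Cl2, 0 °C to rt
Reagents that add atoms: iodine, II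
Why: Appel-type (Garegg–Samuelsson) iodination of the primary alcohol through the alkoxyphosphonium iodide and SN2 displacement.

Step 9
Reactants: 13 primary iodide
Product: 15 cis-fused bicyclo[5.4.0] hydroxy ketone (C10=O, C7–OH, C1–OTBS, C2=C3(Me), C6 Me2), via bridged hemiketal 14 (not isolated)
Conditions: SmI2 (2.5 equiv), Fe(dbm)3 (2 mol%, dbm = dibenzoylmethanate), THF, −30 °C to rt; aq. NH4Cl
Reagents that add atoms: none
Why: Molander intramolecular nucleophilic acyl substitution, in which SmI2 reduces the iodide to an alkylsamarium that adds to the lactone carbonyl in a five-membered-ring-forming mode (C9–C10) to give the samarium alkoxide of hemiketal 14, whose collapse on work-up cleaves O7–C10 and releases the seven-membered C10 ketone with C7–OH, without touching C5, C7 or C11.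

Step 10
Reactants: 15 hydroxy ketone; 16 3-methylbutanoyl chloride
Product: 17 C7 isovalerate of the C10 ketone
Conditions: pyridine, DMAP (cat.), CH2Cl2, 0 °C to rt
Reagents that add atoms: none
Why: DMAP-catalysed acylation of the hindered secondary C7 alcohol, any closed hemiketal 14 being drained through the open hydroxy ketone.

Step 11
Reactants: 17 C7 isovalerate of the C10 ketone
Product: 18 C9=C10 enol triflate
Conditions: KHMDS (1.1 equiv), THF, −78 °C; then PhNTf2, −78 to 0 °C
Reagents that add atoms: N-phenylbis(trifluoromethanesulfonimide), O=S(=O)(N(c1ccccc1)S(=O)(=O)C(F)(F)F)C(F)(F)F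
Why: Kinetic enolisation with a hindered amide base takes a C9 proton rather than the ring-fusion methine H11 or the less acidic ester α-protons, and O-sulfonylation of the potassium enolate fixes the C9=C10 position without epimerising C11.

Step 12
Reactants: 18 C9=C10 enol triflate
Product: 19 diene with C9=C10(Me) and C2=C3(Me), C1–OTBS, C7 isovalerate
Conditions: Pd(PPh3)4 (5 mol%), MeZnCl (2 equiv), THF, rt to 50 °C
Reagents that add atoms: methylzinc chloride, C[Zn]Cl
Why: Negishi cross-coupling of the alkenyl triflate installs the C10 methyl group with retention of the alkene position and tolerates the ester and the silyl ether.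

Step 13
Reactants: 19 diene with C1–OTBS
Product: 20 allylic alcohol (C1–OH)
Conditions: TBAF, AcOH (1:1), THF, 0 °C to rt
Reagents that add atoms: none
Why: Fluoride desilylation of the allylic silyl ether, buffered with acetic acid so that the isovalerate is not cleaved.

Step 14
Reactants: 20 allylic alcohol
Product: 21 dienone (C1=O, C2=C3(Me), C9=C10(Me), C7 isovalerate, cis fusion)
Conditions: MnO2 (activated, excess), CH2Cl2, rt
Reagents that add atoms: none
Why: Chemoselective MnO2 oxidation of the allylic alcohol gives the C1 enone under neutral conditions, so that the doubly activated H11 (α to C1=O and allylic to C9=C10) is not removed and the cis fusion and the C9=C10 position are kept.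

Step 15
Reactants: 21 dienone
Product: 22 epoxy enone (C9,C10-epoxide on the upper face)
Conditions: mCPBA (1.1 equiv), NaHCO3, CH2Cl2, 0 °C; filtration through neutral alumina
Reagents that add atoms: 3-chloroperoxybenzoic acid, OOC(=O)c1cccc(Cl)c1
Why: Prilezhaev epoxidation, in which the peracid takes the electron-rich trisubstituted C9=C10 alkene rather than the enone alkene and approaches from the convex upper face (the face of H11 and H5, opposite C1 on C11 and the C7 acyloxy group), which sets C9 and C10 with the oxygen anti to C4.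

Step 16
Reactants: 22 epoxy enone
Product: 23 cis-fused C9,C10-epoxide with C1 tert-butyldimethylsilyl dienol ether (C1(OTBS)=C2–C3(Me)=C4) and C7 isovalerate
Conditions: TBSOTf (1.3 equiv), Et3N (3 equiv), CH2Cl2, −78 °C, 30 min; cold aq. NaHCO3
Reagents that add atoms: tert-butyldimethylsilyl trifluoromethanesulfonate, CC(C)(C)[Si](C)(C)OS(=O)(=O)C(F)(F)F
Why: Soft enolisation with silyl triflate and amine runs through the O-silyl oxocarbenium ion, which, as in acid-type enolisation of β-alkyl enones, loses a γ-proton (C4) rather than the hindered α′ methine H11 and gives the linear endocyclic dienol ether as the more substituted diene, while low temperature and excess amine keep the epoxide closed.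

Step 17
Reactants: 23 epoxide dienol ether
Product: 24 tricyclic enone with free C9 hydroxyl and C7 isovalerate
Conditions: Et2AlCl (1.5 equiv), CH2Cl2, −78 to −30 °C; aq. Rochelle salt
Reagents that add atoms: none
Why: Proposed new method: Et2AlCl binds the epoxide oxygen and lengthens the C10–O bond toward the tertiary, cation-like C10, and the γ-carbon C4 of the silyl dienol ether, held gauche to C10 across the cis C5–C11 fusion, attacks C10 from the lower face, anti to the departing oxygen; the O-silyl oxocarbenium ion so formed gives up the silyl group to chloride and leaves the C1 enone, which cannot enolise toward the new bridgehead C4, so the strained ring is not reopened. The closest known reaction types are the Lewis acid alkylation of silyl enol ethers by tertiary (SN1-type) electrophiles, the γ-selective vinylogous Mukaiyama reaction and 4-exo-tet epoxide openings by stabilised carbanions. The cyclobutane (C4–C5–C11–C10) closes in 4-exo-tet mode with the C9 oxygen outside the new ring, and the same bond completes the bicyclo[3.1.1]heptenone (bridgeheads C4 and C11) and the bicyclo[4.1.1]octane (bridgeheads C5 and C10). C10 is set by inversion (epoxide oxygen on the upper face, C4 entering from below), C4 by the ring fusion because only its face turned toward C10 can bond, and C9 keeps the configuration fixed in the epoxidation. The step needs γ (C4) attack rather than α (C2) attack and ring closure rather than hydride shift or proton loss from the cation: α attack would give the more strained cyclobutanone (C2–C1–C11–C10) and lose the enone conjugation, and the low temperature and the non-basic aluminium alkoxide disfavour elimination.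

Step 18
Reactants: 24 tricyclic C9 alcohol; 25 tiglic acid
Product: 27 target CNP0194415.1 (C7 isovalerate, C9 tiglate), via tigloyl 2,4,6-trichlorobenzoic anhydride 26 (not isolated)
Conditions: 25, 2,4,6-trichlorobenzoyl chloride, Et3N, toluene, rt; then 24, DMAP, 40 °C
Reagents that add atoms: none
Why: Yamaguchi esterification, in which the mixed anhydride 26 acylates DMAP and the acylpyridinium tigloylates the hindered C9 alcohol without touching the enone or the E geometry of the tiglate.

**Compound list**

1 | propane-1,3-diol | OCCCO | starting material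
2 | 3-[(4-methoxybenzyl)oxy]propan-1-ol | COc1ccc(COCCCO)cc1 | intermediate
3 | 3-methylbuta-1,2-diene | CC(C)=C=C | starting material
4 | 3-[(4-methoxybenzyl)oxy]propanal | COc1ccc(COCCC=O)cc1 | intermediate
5 | (R)-1-[(4-methoxybenzyl)oxy]-4,4-dimethylhex-5-en-3-ol | COc1ccc(COCC[C@@H](O)C(C)(C)C=C)cc1 | intermediate
6 | acryloyl chloride | C=CC(=O)Cl | starting material
7 | (R)-1-[(4-methoxybenzyl)oxy]-4,4-dimethylhex-5-en-3-yl acrylate | COc1ccc(COCC[C@@H](OC(=O)C=C)C(C)(C)C=C)cc1 | intermediate
8 | (R)-6-{2-[(4-methoxybenzyl)oxy]ethyl}-5,5-dimethyl-5,6-dihydro-2H-pyran-2-one | COc1ccc(COCC[C@H]2OC(=O)C=CC2(C)C)cc1 | intermediate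
9 | 3-methylbut-2-enal | CC(C)=CC=O | starting material
10 | (E)-tert-butyl(dimethyl)[(3-methylbuta-1,3-dien-1-yl)oxy]silane | C=C(C)/C=C/O[Si](C)(C)C(C)(C)C | intermediate
11 | cis-fused Diels–Alder lactone: 8-(TBS-oxy)-3-{2-[(4-methoxybenzyl)oxy]ethyl}-4,4,6-trimethyl-3,4,4a,5,8,8a-hexahydro-1H-isochromen-1-one, 3R, H4a and H8a cis and trans to H3 | COc1ccc(COCC[C@H]2OC(=O)[C@@H]3[C@H](O[Si](C)(C)C(C)(C)C)C=C(C)C[C@@H]3C2(C)C)cc1 | intermediate
12 | primary alcohol: 11 with CH2CH2OH side chain | OCC[C@H]1OC(=O)[C@@H]2[C@H](O[Si](C)(C)C(C)(C)C)C=C(C)C[C@@H]2C1(C)C | intermediate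
13 | primary iodide: 11 with CH2CH2I side chain | ICC[C@H]1OC(=O)[C@@H]2[C@H](O[Si](C)(C)C(C)(C)C)C=C(C)C[C@@H]2C1(C)C | intermediate
14 | bridged hemiketal (O7 bridging C7 and C10, C10–OH) | O[C@@]12CC[C@@H](O1)C(C)(C)[C@H]3CC(C)=C[C@@H](O[Si](C)(C)C(C)(C)C)[C@@H]23 | intermediate
15 | cis-fused bicyclo[5.4.0] hydroxy ketone: C10=O, C7–OH, C1–OTBS, C2=C3(Me), C6 Me2 | O=C1CC[C@@H](O)C(C)(C)[C@H]2CC(C)=C[C@@H](O[Si](C)(C)C(C)(C)C)[C@@H]12 | intermediate
16 | 3-methylbutanoyl chloride | CC(C)CC(=O)Cl | starting material
17 | C10 ketone with C7 isovalerate and C1–OTBS | O=C1CC[C@@H](OC(=O)CC(C)C)C(C)(C)[C@H]2CC(C)=C[C@@H](O[Si](C)(C)C(C)(C)C)[C@@H]12 | intermediate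
18 | C9=C10 enol triflate | O=S(=O)(OC1=CC[C@@H](OC(=O)CC(C)C)C(C)(C)[C@H]2CC(C)=C[C@@H](O[Si](C)(C)C(C)(C)C)[C@@H]12)C(F)(F)F | intermediate
19 | diene: C9=C10(Me), C2=C3(Me), C1–OTBS, C7 isovalerate | CC1=CC[C@@H](OC(=O)CC(C)C)C(C)(C)[C@H]2CC(C)=C[C@@H](O[Si](C)(C)C(C)(C)C)[C@@H]12 | intermediate
20 | allylic alcohol: 19 with C1–OH | CC1=CC[C@@H](OC(=O)CC(C)C)C(C)(C)[C@H]2CC(C)=C[C@@H](O)[C@@H]12 | intermediate
21 | cis-fused dienone: C1=O, C2=C3(Me), C9=C10(Me), C7 isovalerate | CC1=CC[C@@H](OC(=O)CC(C)C)C(C)(C)[C@H]2CC(C)=CC(=O)[C@@H]12 | intermediate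
22 | epoxy enone: C9,C10-epoxide on the upper face, C1 enone, C7 isovalerate | O1[C@@H]2C[C@@H](OC(=O)CC(C)C)C(C)(C)[C@@H]3[C@H]([C@]12C)C(=O)C=C(C)C3 | intermediate
23 | cis-fused C9,C10-epoxide, C1 tert-butyldimethylsilyl dienol ether, C7 isovalerate | O1[C@@H]2C[C@@H](OC(=O)CC(C)C)C(C)(C)[C@@H]3[C@H]([C@]12C)C(O[Si](C)(C)C(C)(C)C)=CC(C)=C3 | intermediate
24 | tricyclic enone with free C9 hydroxyl and C7 isovalerate | O[C@@H]1C[C@@H](OC(=O)CC(C)C)C(C)(C)[C@@H]2[C@H]3C(=O)C=C(C)[C@@H]2[C@]31C | intermediate
25 | tiglic acid | C/C=C(\C)C(=O)O | starting material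
26 | tigloyl 2,4,6-trichlorobenzoic anhydride | C/C=C(\C)C(=O)OC(=O)c1c(Cl)cc(Cl)cc1Cl | intermediate
27 | CNP0194415.1: C7 isovalerate, C9 tiglate of the tricyclic enone | C/C=C(\C)C(=O)O[C@@H]1C[C@@H](OC(=O)CC(C)C)C(C)(C)[C@@H]2[C@H]3C(=O)C=C(C)[C@@H]2[C@]31C | target

**Step count**

Total steps: 18. Longest linear sequence: 17 (steps 1–4 and 6–18; step 5 makes the diene).

**Steps most likely to fail**

1. Step 17 (key step). The aluminium-bound epoxide may ionise and the C10 cation may then be consumed by a 1,2-hydride shift from C9 (ketone), by proton loss from the C10 methyl group (allylic alcohol) or by attack through C2, before the strained four-membered ring closes.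
   Fallback with known chemistry, from 23 back to 24: dienol ether 23 is treated with PhSCl (CH2Cl2, −78 °C), which sulfenylates O-silyl dienolates at the γ-carbon and gives the 4-phenylthio epoxy enone F1. Cs2CO3 in DMF then forms the sulfur-stabilised extended enolate, which opens the epoxide at C10 in the 4-exo-tet manner of the Stork epoxynitrile cyclisation and gives the bridgehead sulfide alcohol F2. Hydrogenolysis of the C4–S bond with acetone-deactivated Raney Ni in ethanol rejoins the route at alcohol 24.

2. Step 6. The cycloaddition may be slow at the β-carbon C5, which sits next to the quaternary C6, and the silyl Lewis acid may meanwhile desilylate or oligomerise the dienol ether.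
   Fallback, from 5 back to 11: alcohol 5 is esterified with (phenylsulfonyl)acetic acid (DCC, DMAP) to the sulfonylacetate F3. The vinyl group is cleaved (OsO4 cat., NaIO4, 2,6-lutidine) to the aldehyde F4, and an intramolecular Knoevenagel condensation (piperidinium acetate, benzene, reflux) closes the 3-(phenylsulfonyl) unsaturated lactone F5. This doubly activated dienophile should add diene 10 thermally (toluene, 60 °C) with the same regiochemistry and facial sense to give the sulfonyl cycloadduct F6. Reductive desulfonylation (SmI2, THF–MeOH, −78 °C), with kinetic protonation of the lactone enolate from the convex face, gives the cis-fused lactone 11.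

3. Step 16. Enolisation may lose regiocontrol and take the α′ proton H11 instead of the γ proton at C4, which would open the neighbouring epoxide by β-elimination; the silyl triflate may also open the epoxide directly.
   Fallback, from 22 back to 24: epoxy enone 22 is deprotonated by the iron-catalysed Grignard method for linear dienolates (MeMgBr, FeCl3 5 mol%, Et2O, −20 °C) and the magnesium dienolate is trapped with TMSCl, Et3N and DMPU to give the trimethylsilyl dienol ether F7. This route is anionic and uses neither silyl triflate nor the oxocarbenium ion. F7 takes the place of 23 in step 17 and the route is rejoined at alcohol 24.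

**Further compounds**

F1 | step 17 | 4-phenylthio epoxy enone (22 with SPh on C4, either C4 epimer) | O1[C@@H]2C[C@@H](OC(=O)CC(C)C)C(C)(C)[C@@H]3[C@H]([C@]12C)C(=O)C=C(C)C3Sc1ccccc1
F2 | step 17 | bridgehead sulfide alcohol (24 with SPh on C4) | O[C@@H]1C[C@@H](OC(=O)CC(C)C)C(C)(C)[C@@H]2[C@H]3C(=O)C=C(C)[C@]2(Sc2ccccc2)[C@]31C
F3 | step 6 | (R)-1-[(4-methoxybenzyl)oxy]-4,4-dimethylhex-5-en-3-yl 2-(phenylsulfonyl)acetate | COc1ccc(COCC[C@@H](OC(=O)CS(=O)(=O)c2ccccc2)C(C)(C)C=C)cc1
F4 | step 6 | (R)-5-[(4-methoxybenzyl)oxy]-2,2-dimethyl-1-oxopentan-3-yl 2-(phenylsulfonyl)acetate | COc1ccc(COCC[C@@H](OC(=O)CS(=O)(=O)c2ccccc2)C(C)(C)C=O)cc1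
F5 | step 6 | (R)-6-{2-[(4-methoxybenzyl)oxy]ethyl}-5,5-dimethyl-3-(phenylsulfonyl)-5,6-dihydro-2H-pyran-2-one | COc1ccc(COCC[C@H]2OC(=O)C(S(=O)(=O)c3ccccc3)=CC2(C)C)cc1
F6 | step 6 | sulfonyl cycloadduct (11 with SO2Ph on C11 in place of H) | COc1ccc(COCC[C@H]2OC(=O)[C@]3(S(=O)(=O)c4ccccc4)[C@H](O[Si](C)(C)C(C)(C)C)C=C(C)C[C@@H]3C2(C)C)cc1
F7 | step 16 | trimethylsilyl dienol ether analogue of 23 | O1[C@@H]2C[C@@H](OC(=O)CC(C)C)C(C)(C)[C@@H]3[C@H]([C@]12C)C(O[Si](C)(C)C)=CC(C)=C3
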